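**Plan** (tetralin numbering: ring B = C1–C4 with C2a and C3a the two CH2OH carbons; ring A = C4a–C8a with OMe on C6 and C8 and OH on C7; ring C = the pendant syringyl ring on C1)

- Retrosynthetic cuts, in order: the three O–Si bonds; C2–C2a (one-carbon homologation of a C2 boronate); C1–H and C2–B together (hydroboration of a C1=C2 alkene); C1–ring C (aryllithium on a 1-tetralone, then dehydration); C4–C4a (closure of ring B); C1–C8a (aryllithium on a lactone).
- Forward: lithiated ring A opens a lactone made from (S)-paraconic acid (C1–C8a), the freed C4 alcohol becomes an iodide, ring B closes by attack of C4a on C4, ring C is added to the C1 ketone, and C2a is added last.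
- Enabling feature: the C7 oxygen of ring A is para to C4a, so the ring A phenoxide is a vinylogous enolate whose nucleophilic carbon is C4a. C4 is a primary iodide three atoms from C8a, so the closure is 6-exo-tet; O7 cannot reach C4 and the other activated positions (C6, C8) carry OMe.
- Stereochemistry: C3 comes from (S)-paraconic acid and is not epimerisable after step 1. C1 and C2 are set together by syn hydroboration of C1=C2 on the face anti to the C3 substituent, and boron is exchanged for carbon with retention.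

Key step: step 5

Assumption: (S)-paraconic acid is taken as a purchasable chiral-pool acid; the other two starting materials are catalogue phenols.

**Step 1**
Reactants: 1 (S)-paraconic acid
Product: 3 (S)-4-{[tert-butyl(diphenyl)silyl]oxymethyl}oxolan-2-one, via hydroxymethyl lactone 2 (not isolated)
Conditions: BH3·SMe2, THF, 0 °C to rt; MeOH, concentrate; then TBDPSCl, imidazole, CH2Cl2, 0 °C
Reagents that add atoms: tert-butyl(chloro)diphenylsilane, CC(C)(C)[Si](Cl)(c1ccccc1)c1ccccc1
Why: Acid-selective borane reduction leaves the lactone alone, and the primary alcohol 2 is silylated at once so that translactonisation, which would exchange the two CH2O arms on C3 and racemise it, cannot set in.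

**Step 2**
Reactants: 4 2,6-dimethoxyphenol
Product: 5 (2,6-dimethoxyphenoxy)tri(propan-2-yl)silane
Conditions: TIPSCl, imidazole, DMF, 40 °C
Reagents that add atoms: chlorotri(propan-2-yl)silane, CC(C)[Si](Cl)(C(C)C)C(C)C
Why: Silyl ether formation; the bulky aryl silyl ether tolerates butyllithium and is the fluoride-labile trigger for step 5.

**Step 3**
Reactants: 5 (2,6-dimethoxyphenoxy)tri(propan-2-yl)silane; 3 (S)-4-{[tert-butyl(diphenyl)silyl]oxymethyl}oxolan-2-one
Product: 7 (S)-3-{[tert-butyl(diphenyl)silyl]oxymethyl}-1-[2,4-dimethoxy-3-(triisopropylsilyloxy)phenyl]-4-hydroxybutan-1-one, via aryllithium 6 (not isolated)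
Conditions: 5, n-BuLi, TMEDA, THF, 0 °C; then 3, −78 °C; aq. NH4Cl at −78 °C
Reagents that add atoms: none
Why: Directed ortho-metalation beside a methoxy group (the two possible sites are equivalent) is followed by nucleophilic acyl substitution on the lactone, whose tetrahedral lithium lactolate persists at −78 °C and so stops at the ketone; this makes C1–C8a and frees the C4 hydroxyl without touching C3.

**Step 4**
Reactants: 7 (S)-3-{[tert-butyl(diphenyl)silyl]oxymethyl}-1-[2,4-dimethoxy-3-(triisopropylsilyloxy)phenyl]-4-hydroxybutan-1-one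
Product: 8 (R)-3-{[tert-butyl(diphenyl)silyl]oxymethyl}-1-[2,4-dimethoxy-3-(triisopropylsilyloxy)phenyl]-4-iodobutan-1-one
Conditions: PPh3, iodine, imidazole, CH2Cl2, 0 °C to rt
Reagents that add atoms: iodine, [I][I]
Why: Appel iodination of the primary alcohol under buffered conditions that leave the ketone and both silyl ethers intact (the descriptor changes only because iodine outranks oxygen).

**Step 5**
Reactants: 8 (R)-3-{[tert-butyl(diphenyl)silyl]oxymethyl}-1-[2,4-dimethoxy-3-(triisopropylsilyloxy)phenyl]-4-iodobutan-1-one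
Product: 11 (R)-3-{[tert-butyl(diphenyl)silyl]oxymethyl}-7-hydroxy-6,8-dimethoxy-3,4-dihydronaphthalen-1(2H)-one, via phenoxide 9 (not isolated), via cyclohexadienone 10 (not isolated)
Conditions: TBAF (1.05 equiv), THF, −20 °C, 15 min; then CF3CH2OH (0.005 M), 50 °C
Reagents that add atoms: none
Why: Fluoride cleaves the aryl O–Si bond selectively (a phenoxide leaves far more readily than the alkoxide of the alkyl silyl ether), and phenoxide 9, a vinylogous enolate, attacks the primary iodide C4 through its para carbon C4a in an SN2 displacement to give the cross-conjugated cyclohexadienone 10, which tautomerises to phenol 11. The closest known reaction type is the intramolecular para C-alkylation of phenoxides (aryl participation, Ar2-6), a dearomatisation–rearomatisation of ring A. Ring B closes in the 6-exo-tet mode, C4a onto C4 with iodide leaving outside the new ring. No lasting stereocentre is formed, since C4a of 10 becomes planar again on tautomerisation, and C3 is neither acidic nor a reacting centre, so it is carried through unchanged. The step needs C- over O-alkylation and phenoxide over ketone-enolate reactivity: O7 lies between two methoxy groups and cannot reach C4 within the molecule, trifluoroethanol hydrogen-bonds to the oxygen and high dilution disfavours ether formation between molecules, and with no base stronger than the phenoxide the C2–H bonds should not ionise, so three-membered ring closure from C2 is not expected. Of the carbons ortho and para to O7 only C4a bears hydrogen, so only attack there can lead back to an arene.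

**Step 6**
Reactants: 11 (R)-3-{[tert-butyl(diphenyl)silyl]oxymethyl}-7-hydroxy-6,8-dimethoxy-3,4-dihydronaphthalen-1(2H)-one
Product: 12 (R)-3-{[tert-butyl(diphenyl)silyl]oxymethyl}-6,8-dimethoxy-7-(triisopropylsilyloxy)-3,4-dihydronaphthalen-1(2H)-one
Conditions: TIPSCl, imidazole, DMF, 40 °C
Reagents that add atoms: chlorotri(propan-2-yl)silane, CC(C)[Si](Cl)(C(C)C)C(C)C
Why: Silyl ether formation; the phenol freed in step 5 is masked again so that the organometallic steps 8 and 10 meet no acidic proton.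

**Step 7**
Reactants: 13 4-bromo-2,6-dimethoxyphenol
Product: 14 (4-bromo-2,6-dimethoxyphenoxy)tri(propan-2-yl)silane
Conditions: TIPSCl, imidazole, DMF, 40 °C
Reagents that add atoms: chlorotri(propan-2-yl)silane, CC(C)[Si](Cl)(C(C)C)C(C)C
Why: Silyl ether formation; it gives the ring C donor in a form that undergoes clean bromine–lithium exchange.

**Step 8**
Reactants: 14 (4-bromo-2,6-dimethoxyphenoxy)tri(propan-2-yl)silane; 12 (R)-3-{[tert-butyl(diphenyl)silyl]oxymethyl}-6,8-dimethoxy-7-(triisopropylsilyloxy)-3,4-dihydronaphthalen-1(2H)-one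
Product: 17 (3R)-3-{[tert-butyl(diphenyl)silyl]oxymethyl}-1-[3,5-dimethoxy-4-(triisopropylsilyloxy)phenyl]-6,8-dimethoxy-7-(triisopropylsilyloxy)-3,4-dihydronaphthalene, via aryllithium 15 (not isolated), via tertiary carbinol 16 (not isolated)
Conditions: 14, n-BuLi, THF, −78 °C; then 12, LaCl3·2LiCl, −78 to 0 °C; aq. NH4Cl; then TsOH·H2O (cat.), CH2Cl2, rt
Reagents that add atoms: none
Why: Bromine–lithium exchange gives 15, whose 1,2-addition to the ketone (the lanthanum salt favours addition over enolisation) gives carbinol 16, and acid-catalysed E1 dehydration of this doubly benzylic alcohol can only give the C1=C2 alkene; C3 is unaffected.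

**Step 9**
Reactants: 17 (3R)-3-{[tert-butyl(diphenyl)silyl]oxymethyl}-1-[3,5-dimethoxy-4-(triisopropylsilyloxy)phenyl]-6,8-dimethoxy-7-(triisopropylsilyloxy)-3,4-dihydronaphthalene
Product: 19 2-[(1S,2R,3R)-3-{[tert-butyl(diphenyl)silyl]oxymethyl}-1-[3,5-dimethoxy-4-(triisopropylsilyloxy)phenyl]-6,8-dimethoxy-7-(triisopropylsilyloxy)-1,2,3,4-tetrahydronaphthalen-2-yl]-4,4,5,5-tetramethyl-1,3,2-dioxaborolane, via alkylborane 18 (not isolated)
Conditions: BH3·SMe2 (3 equiv), THF, 0 °C to rt; then pinacol, rt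
Reagents that add atoms: borane–dimethyl sulfide, C[S+](C)[BH3-]; pinacol, CC(C)(O)C(C)(C)O
Why: Hydroboration puts boron on the less substituted C2 and should approach the face anti to the bulky C3 silyloxymethyl group, and because H and B add syn this one event sets C2 (boron trans to C3a) and C1 (H cis to boron, hence ring C trans to boron); pinacol then turns the monoalkylborane 18 into a stable boronic ester.

**Step 10**
Reactants: 19 2-[(1S,2R,3R)-3-{[tert-butyl(diphenyl)silyl]oxymethyl}-1-[3,5-dimethoxy-4-(triisopropylsilyloxy)phenyl]-6,8-dimethoxy-7-(triisopropylsilyloxy)-1,2,3,4-tetrahydronaphthalen-2-yl]-4,4,5,5-tetramethyl-1,3,2-dioxaborolane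
Product: 21 [(1S,2R,3R)-3-{[tert-butyl(diphenyl)silyl]oxymethyl}-1-[3,5-dimethoxy-4-(triisopropylsilyloxy)phenyl]-6,8-dimethoxy-7-(triisopropylsilyloxy)-1,2,3,4-tetrahydronaphthalen-2-yl]methanol, via homologated boronate 20 (not isolated)
Conditions: BrCH2Cl, n-BuLi, THF, −78 °C to rt; then H2O2, aq. NaOH, 0 °C
Reagents that add atoms: bromochloromethane, ClCBr; hydrogen peroxide, OO
Why: Matteson homologation: chloromethyllithium forms the boronate complex and C2 migrates from boron to carbon with retention to give 20, whose new C–B bond is oxidised to the C2a alcohol.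

**Step 11**
Reactants: 21 [(1S,2R,3R)-3-{[tert-butyl(diphenyl)silyl]oxymethyl}-1-[3,5-dimethoxy-4-(triisopropylsilyloxy)phenyl]-6,8-dimethoxy-7-(triisopropylsilyloxy)-1,2,3,4-tetrahydronaphthalen-2-yl]methanol
Product: 22 (1S,2R,3R)-1-(4-hydroxy-3,5-dimethoxyphenyl)-2,3-bis(hydroxymethyl)-6,8-dimethoxy-1,2,3,4-tetrahydronaphthalen-7-ol (lyoniresinol, the target)
Conditions: TBAF, AcOH, THF, rt
Reagents that add atoms: none
Why: Fluoride-mediated desilylation removes the two aryl silyl ethers and the alkyl silyl ether in one operation without touching a stereocentre.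

**Compound list**

1 | (S)-paraconic acid, (3S)-5-oxooxolane-3-carboxylic acid | O=C1C[C@H](C(=O)O)CO1 | starting material
2 | (R)-4-(hydroxymethyl)oxolan-2-one | O=C1C[C@H](CO)CO1 | intermediate (not isolated)
3 | (S)-4-{[tert-butyl(diphenyl)silyl]oxymethyl}oxolan-2-one | O=C1C[C@H](CO[Si](c2ccccc2)(c2ccccc2)C(C)(C)C)CO1 | intermediate
4 | 2,6-dimethoxyphenol | COc1cccc(OC)c1O | starting material
5 | (2,6-dimethoxyphenoxy)tri(propan-2-yl)silane | COc1cccc(OC)c1O[Si](C(C)C)(C(C)C)C(C)C | intermediate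
6 | [2,4-dimethoxy-3-(triisopropylsilyloxy)phenyl]lithium | [Li]c1ccc(OC)c(O[Si](C(C)C)(C(C)C)C(C)C)c1OC | intermediate (not isolated)
7 | (S)-3-{[tert-butyl(diphenyl)silyl]oxymethyl}-1-[2,4-dimethoxy-3-(triisopropylsilyloxy)phenyl]-4-hydroxybutan-1-one | COc1ccc(C(=O)C[C@H](CO[Si](c2ccccc2)(c2ccccc2)C(C)(C)C)CO)c(OC)c1O[Si](C(C)C)(C(C)C)C(C)C | intermediate
8 | (R)-3-{[tert-butyl(diphenyl)silyl]oxymethyl}-1-[2,4-dimethoxy-3-(triisopropylsilyloxy)phenyl]-4-iodobutan-1-one | COc1ccc(C(=O)C[C@H](CO[Si](c2ccccc2)(c2ccccc2)C(C)(C)C)CI)c(OC)c1O[Si](C(C)C)(C(C)C)C(C)C | intermediate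
9 | tetrabutylammonium 3-[(3R)-3-{[tert-butyl(diphenyl)silyl]oxymethyl}-4-iodobutanoyl]-2,6-dimethoxyphenoxide | COc1ccc(C(=O)C[C@H](CO[Si](c2ccccc2)(c2ccccc2)C(C)(C)C)CI)c(OC)c1[O-].CCCC[N+](CCCC)(CCCC)CCCC | intermediate (not isolated)
10 | (3R)-3-{[tert-butyl(diphenyl)silyl]oxymethyl}-6,8-dimethoxy-3,4-dihydronaphthalene-1,7(2H,4aH)-dione (either configuration at C4a) | COC1=CC2C[C@@H](CO[Si](c3ccccc3)(c3ccccc3)C(C)(C)C)CC(=O)C2=C(OC)C1=O | intermediate (not isolated)
11 | (R)-3-{[tert-butyl(diphenyl)silyl]oxymethyl}-7-hydroxy-6,8-dimethoxy-3,4-dihydronaphthalen-1(2H)-one | COc1cc2C[C@@H](CO[Si](c3ccccc3)(c3ccccc3)C(C)(C)C)CC(=O)c2c(OC)c1O | intermediate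
12 | (R)-3-{[tert-butyl(diphenyl)silyl]oxymethyl}-6,8-dimethoxy-7-(triisopropylsilyloxy)-3,4-dihydronaphthalen-1(2H)-one | COc1cc2C[C@@H](CO[Si](c3ccccc3)(c3ccccc3)C(C)(C)C)CC(=O)c2c(OC)c1O[Si](C(C)C)(C(C)C)C(C)C | intermediate
13 | 4-bromo-2,6-dimethoxyphenol | COc1cc(Br)cc(OC)c1O | starting material
14 | (4-bromo-2,6-dimethoxyphenoxy)tri(propan-2-yl)silane | COc1cc(Br)cc(OC)c1O[Si](C(C)C)(C(C)C)C(C)C | intermediate
15 | [3,5-dimethoxy-4-(triisopropylsilyloxy)phenyl]lithium | [Li]c1cc(OC)c(O[Si](C(C)C)(C(C)C)C(C)C)c(OC)c1 | intermediate (not isolated)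
16 | (3R)-3-{[tert-butyl(diphenyl)silyl]oxymethyl}-1-[3,5-dimethoxy-4-(triisopropylsilyloxy)phenyl]-6,8-dimethoxy-7-(triisopropylsilyloxy)-1,2,3,4-tetrahydronaphthalen-1-ol (both C1 epimers) | COc1cc2C[C@@H](CO[Si](c3ccccc3)(c3ccccc3)C(C)(C)C)CC(O)(c3cc(OC)c(O[Si](C(C)C)(C(C)C)C(C)C)c(OC)c3)c2c(OC)c1O[Si](C(C)C)(C(C)C)C(C)C | intermediate (not isolated)
17 | (3R)-3-{[tert-butyl(diphenyl)silyl]oxymethyl}-1-[3,5-dimethoxy-4-(triisopropylsilyloxy)phenyl]-6,8-dimethoxy-7-(triisopropylsilyloxy)-3,4-dihydronaphthalene (C1=C2 alkene, locants of the target) | COc1cc2C[C@@H](CO[Si](c3ccccc3)(c3ccccc3)C(C)(C)C)C=C(c3cc(OC)c(O[Si](C(C)C)(C(C)C)C(C)C)c(OC)c3)c2c(OC)c1O[Si](C(C)C)(C(C)C)C(C)C | intermediate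
18 | [(1S,2R,3R)-3-{[tert-butyl(diphenyl)silyl]oxymethyl}-1-[3,5-dimethoxy-4-(triisopropylsilyloxy)phenyl]-6,8-dimethoxy-7-(triisopropylsilyloxy)-1,2,3,4-tetrahydronaphthalen-2-yl]borane | COc1cc([C@H]2c3c(cc(OC)c(O[Si](C(C)C)(C(C)C)C(C)C)c3OC)C[C@@H](CO[Si](c4ccccc4)(c4ccccc4)C(C)(C)C)[C@@H]2B)cc(OC)c1O[Si](C(C)C)(C(C)C)C(C)C | intermediate (not isolated)
19 | 2-[(1S,2R,3R)-3-{[tert-butyl(diphenyl)silyl]oxymethyl}-1-[3,5-dimethoxy-4-(triisopropylsilyloxy)phenyl]-6,8-dimethoxy-7-(triisopropylsilyloxy)-1,2,3,4-tetrahydronaphthalen-2-yl]-4,4,5,5-tetramethyl-1,3,2-dioxaborolane | COc1cc([C@H]2c3c(cc(OC)c(O[Si](C(C)C)(C(C)C)C(C)C)c3OC)C[C@@H](CO[Si](c4ccccc4)(c4ccccc4)C(C)(C)C)[C@@H]2B5OC(C)(C)C(C)(C)O5)cc(OC)c1O[Si](C(C)C)(C(C)C)C(C)C | intermediate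
20 | 2-{[(1S,2R,3R)-3-{[tert-butyl(diphenyl)silyl]oxymethyl}-1-[3,5-dimethoxy-4-(triisopropylsilyloxy)phenyl]-6,8-dimethoxy-7-(triisopropylsilyloxy)-1,2,3,4-tetrahydronaphthalen-2-yl]methyl}-4,4,5,5-tetramethyl-1,3,2-dioxaborolane | COc1cc([C@H]2c3c(cc(OC)c(O[Si](C(C)C)(C(C)C)C(C)C)c3OC)C[C@@H](CO[Si](c4ccccc4)(c4ccccc4)C(C)(C)C)[C@@H]2CB5OC(C)(C)C(C)(C)O5)cc(OC)c1O[Si](C(C)C)(C(C)C)C(C)C | intermediate (not isolated)
21 | [(1S,2R,3R)-3-{[tert-butyl(diphenyl)silyl]oxymethyl}-1-[3,5-dimethoxy-4-(triisopropylsilyloxy)phenyl]-6,8-dimethoxy-7-(triisopropylsilyloxy)-1,2,3,4-tetrahydronaphthalen-2-yl]methanol | COc1cc([C@H]2c3c(cc(OC)c(O[Si](C(C)C)(C(C)C)C(C)C)c3OC)C[C@@H](CO[Si](c4ccccc4)(c4ccccc4)C(C)(C)C)[C@@H]2CO)cc(OC)c1O[Si](C(C)C)(C(C)C)C(C)C | intermediate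
22 | (1S,2R,3R)-1-(4-hydroxy-3,5-dimethoxyphenyl)-2,3-bis(hydroxymethyl)-6,8-dimethoxy-1,2,3,4-tetrahydronaphthalen-7-ol (lyoniresinol) | COc1cc([C@H]2c3c(cc(OC)c(O)c3OC)C[C@@H](CO)[C@@H]2CO)cc(OC)c1O | target

**Totals and risks**

Total step count: 11. Longest linear sequence: 9 steps (steps 1, 3, 4, 5, 6, 8, 9, 10, 11).

Steps most likely to fail:

Step 5. What may go wrong: ether formation between molecules through the phenoxide oxygen, or ionisation of C2–H followed by three-membered ring closure, could outrun attack through C4a. Fallback, setting out from 14 and 3 and returning at 12: 14 is deprotonated between the methoxy and bromo substituents with lithium 2,2,6,6-tetramethylpiperidide (LiTMP) at −78 °C and the aryllithium is added to 3, giving (S)-1-[6-bromo-2,4-dimethoxy-3-(triisopropylsilyloxy)phenyl]-3-{[tert-butyl(diphenyl)silyl]oxymethyl}-4-hydroxybutan-1-one F1. Appel iodination as in step 4 gives the (R)-4-iodo analogue F2. An intramolecular nickel-catalysed reductive cross-electrophile coupling (NiBr2(dme), 4,4'-di-tert-butyl-2,2'-bipyridine, Zn, DMA) then joins the C4a–Br carbon to the C4–I carbon and gives 12 directly, so step 6 is not needed. The C4–C4a bond is then made by a metal-mediated coupling of two halides instead of by an ionic alkylation, which removes both competing pathways.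

Step 9. What may go wrong: poor facial selectivity of borane addition, if the C3 substituent sits pseudo-equatorial and shields neither face well. Fallback, from 17 to 19: copper-catalysed protoboration (CuCl, NaOtBu, an enantiopure bisphosphine of the matched hand, B2pin2, MeOH, THF). The copper–boryl species adds syn with boron on C2 and copper on the benzylic C1, and protonolysis of the C–Cu bond with retention delivers 19 directly, the face now being chosen by the catalyst and not by the substrate. No new compound arises (entry F0).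

Step 8. What may go wrong: enolisation of the hindered, electron-rich ketone instead of addition, returning 12. Fallback, setting out from 12 and 14 and returning at 17: 12 is converted (LiN(SiMe3)2, PhNTf2, THF, −78 °C; only C2 carries α-hydrogens) into (3R)-3-{[tert-butyl(diphenyl)silyl]oxymethyl}-6,8-dimethoxy-7-(triisopropylsilyloxy)-3,4-dihydronaphthalen-1-yl trifluoromethanesulfonate F3. 14 is borylated (B2pin2, PdCl2(dppf), KOAc, dioxane) to 2-[3,5-dimethoxy-4-(triisopropylsilyloxy)phenyl]-4,4,5,5-tetramethyl-1,3,2-dioxaborolane F4. Suzuki–Miyaura coupling of F3 with F4 (Pd(PPh3)4, K3PO4, dioxane–water) gives 17, with the enolate serving the route instead of defeating it.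

**Further compounds**

F1 | step 5 | (S)-1-[6-bromo-2,4-dimethoxy-3-(triisopropylsilyloxy)phenyl]-3-{[tert-butyl(diphenyl)silyl]oxymethyl}-4-hydroxybutan-1-one | COc1cc(Br)c(C(=O)C[C@H](CO[Si](c2ccccc2)(c2ccccc2)C(C)(C)C)CO)c(OC)c1O[Si](C(C)C)(C(C)C)C(C)C
F2 | step 5 | (R)-1-[6-bromo-2,4-dimethoxy-3-(triisopropylsilyloxy)phenyl]-3-{[tert-butyl(diphenyl)silyl]oxymethyl}-4-iodobutan-1-one | COc1cc(Br)c(C(=O)C[C@H](CO[Si](c2ccccc2)(c2ccccc2)C(C)(C)C)CI)c(OC)c1O[Si](C(C)C)(C(C)C)C(C)C
F0 | step 9 | none | none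
F3 | step 8 | (3R)-3-{[tert-butyl(diphenyl)silyl]oxymethyl}-6,8-dimethoxy-7-(triisopropylsilyloxy)-3,4-dihydronaphthalen-1-yl trifluoromethanesulfonate | COc1cc2C[C@@H](CO[Si](c3ccccc3)(c3ccccc3)C(C)(C)C)C=C(OS(=O)(=O)C(F)(F)F)c2c(OC)c1O[Si](C(C)C)(C(C)C)C(C)C
F4 | step 8 | 2-[3,5-dimethoxy-4-(triisopropylsilyloxy)phenyl]-4,4,5,5-tetramethyl-1,3,2-dioxaborolane | COc1cc(B2OC(C)(C)C(C)(C)O2)cc(OC)c1O[Si](C(C)C)(C(C)C)C(C)C
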